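(The readings are simulated on assumed constants; the scatter is artificial.)

Slowness is what I read first: at 4.00 min the epsilon run keeps 23.6% of its substrate and the theta run 22.3%, although the theta charge is 1.59 times the epsilon charge.

| setting | epsilon | theta | flask |
|---|---|---|---|
| substrate | 0.029 M | 0.046 M | 0.021 M |
| gas | 3.6 mM (held) | 3.6 mM (held) | 3.6 mM (held) |
| remark | run made earlier | run made earlier |  |
| time |  |  | 6.0 min |

- epsilon (time / min: product / %, substrate / %): 0.250: 7.2, 86.3; 0.417: 13.0, 81.1; 0.667: 18.2, 73.5; 1.00: 27.9, 64.0; 1.50: 36.6, 52.9; 2.50: 53.0, 37.8; 4.00: 67.1, 23.6
- theta (time / min: product / %, substrate / %): 0.500: 16.1, 76.9; 1.00: 27.6, 64.6; 1.50: 38.0, 53.7; 2.00: 42.7, 46.1; 2.50: 52.0, 38.8; 3.00: 59.2, 32.2; 4.00: 68.2, 22.3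

(standard deviation of a reading: 1 percentage point)

- at the start none of partner is dissolved
- candidate steps: gas <-> partner; intermediate A <-> intermediate B; substrate <-> intermediate A; substrate -> product; intermediate B -> decomposed reagent; partner + intermediate A <-> intermediate C

- amount of product at 6.0 min, in percent of the substrate charged
- the change that raises the amount of product at 6.0 min, in percent of the substrate charged most ("none" if none brings more than 2 percentage points) (south / north / none)
- amount of product at 6.0 min, in percent of the substrate charged, after north

- south: doubling the transfer coefficient of the gas, all else as stated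
- north: doubling the saturation concentration of gas, all else as stated

So I lay the runs over each other and carry their fractions to the flask, but its charge lies below both. I follow one molecule of substrate and ask its chance per minute of becoming product: the product gained over a stretch, divided by the logarithmic mean substrate and the minutes. This product chance, a first-order rate constant, reads 0.336 min⁻¹ in the epsilon run from 1.50 min to 4.00 min. Substrate in that run falls at 0.323 min⁻¹ over that stretch. So I expect the flask to hold 12.4% substrate and 78.8% product at 6.0 min.

The forecast says 79% (75.5% to 82%), none for the best change, and 79% after north (74% to 83%): “Partner looks kinetically unimportant”.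

The flask gives 79.2% and none: south moves it −0.99 percentage points and north −2.3 points, to 76.9%.

    gas ⇌ partner, rate k1*(csat - [partner]) (kL = 0.470 min⁻¹)
    intermediate A ⇌ intermediate B (K = 0.410, k = 0.230 min⁻¹)
    substrate ⇌ intermediate A (K = 0.120, k = 0.370 min⁻¹)
    substrate → product (k = 0.340 min⁻¹)
    intermediate B → decomposed reagent (k = 0.210 min⁻¹)
    partner + intermediate A ⇌ intermediate C (K = 690 M⁻¹, k = 210 M⁻¹ min⁻¹)

In the flask, substrate and intermediate A relax by the step between them, taken by itself, with a half-life of 0.201 min, while the product chance read in the epsilon run gives a half-life of 2.06 min, about ten times as long. From 3.00 min to 6.0 min that chance reckons 21 points of product, and the flask gains 21 points. For the neighbour read at 15 min, with 1.68% substrate left, it reckons 16 points beyond the flask, and the neighbour shows 15 points.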